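Remark on the chemistry: asplenetin has no stereocentre, no stereogenic axis and no configurational double bond. It is achiral, so the given SMILES already defines the single compound to be made and no stereocontrol is required.

Remark on notation: catalyst-bound organometallic species of the catalytic cycles are described in words in the Why lines and are not numbered.

## Structural features

Asplenetin is a flavone: a 4H-chromen-4-one in which a 5,7-dihydroxylated benzo ring (ring A, phloroglucinol type) is fused through C4a–C8a to a γ-pyranone (ring C: O1, C2, C3, C4). C2 carries a 3,4,5-trihydroxyphenyl group (ring B, pyrogallol type) through the C2–C1' bond. C3 carries a saturated 3-methylbutyl (isopentyl) chain, so the C2=C3 double bond is fully substituted: aryl and O1 on C2, alkyl and the C4 carbonyl on C3. There are no stereocentres. The fragile groups are the five phenols: ring B is easily oxidised by air, base or Cu(II), and the 5-OH is hydrogen-bonded to C4=O. The real difficulty is the regiodefined, tetrasubstituted C2=C3 unit with an unactivated sp3 chain on C3. This position cannot be alkylated cleanly on a preformed flavone, and it makes the usual acyl-transfer chemistry congested. The key step exploits the fact that C3 and C2, with their isopentyl and aryl substituents, have the connectivity of an unsymmetrical aryl–alkyl acetylene, while O1, C8a, C4a and C4 are the phenol oxygen, two ring carbons and the formyl carbon of a salicylaldehyde. In one sentence: a rhodium-catalysed oxidative formyl C–H/O–H annulation of a salicylaldehyde with an aryl(isopentyl)acetylene builds ring C and both of its substituents at once.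

## Logic of the disconnections

**6 ⇒ 5.** The five phenolic O–H bonds of 6 are traced back to five O–CH3 bonds. The reason is that a free pyrogallol ring would not survive the Cu(II) oxidant of the key step, and both building blocks are sold as their methyl ethers. The gain is that no protecting-group step is needed before the key step. The demand on the forward step is exhaustive cleavage of five aryl methyl ethers, including the non-chelated one at C7, without harm to ring C, followed by oxygen-free isolation.

**5 ⇒ 3 + 4.** The C3–C4 bond and the O1–C2 bond of ring C are cut. This removes the C2=C3 unit with both of its substituents as one alkyne, 3, and leaves ring A with O1 and C4 as 4, whose formyl carbon becomes C4. The gain is large: ring C, the tetrasubstituted double bond, the C3 chain and the C2 aryl group all come from one operation on two simple partners. The forward step must activate the formyl C–H bond without decarbonylation and insert 3 so that the alkyl-bearing carbon bonds to C4. It must then close the C–O bond under oxidative turnover.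

**3 ⇒ 1 + 2.** The C(sp2)–C(sp) bond between ring B and the alkyne is cut, giving 1 and 2, both commercial. The gain is full convergence: the chain and ring B are joined in one catalytic step. The demand is a clean cross-coupling at an electron-rich aryl iodide without oxidative dimerisation of 2.

## Other disconnections considered

**Alternative 1:** (the first that comes to mind) cut O1–C2 and C2–C3, so that C2 with ring B is delivered as a galloyl unit to an A-ring ketone that already carries the chain. The forward key step is the Baker–Venkataraman O→C aroyl shift of ester A1 (3,5-dimethoxy-2-(5-methylhexanoyl)phenyl 3,4,5-trimethoxybenzoate) to the 2-alkyl-1,3-diketone A2, followed by acid cyclodehydration to 5. The chosen plan is preferred on two grounds. First, the enolate in A1 is secondary and must attack an electron-rich, hindered benzoate to give a congested 2-alkyl-1,3-dione, so the shift is slower and more prone to ester cleavage than in the 3-unsubstituted series. Second, A1 needs a Friedel–Crafts acylation of a phloroglucinol ether (ortho/para ambiguity) and an esterification first, so the sequence runs to at least five linear steps against three.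

**Alternative 2:** cut the C3–CH2 bond of the side chain. The forward key step is a Negishi coupling of 3-methylbutylzinc bromide with the 3-iodoflavone A4, itself obtained by ICl-induced cyclisation of ynone A3. The chosen plan is preferred because the flavone core must first be built without the chain and then functionalised, at least five steps in all. In addition, the coupling takes place at a vinyl iodide flanked by C4=O and the 2-aryl group, with an sp3 partner bearing β-hydrogens, so β-hydride elimination and protodeiodination are expected to compete. In the chosen plan the chain rides in on the alkyne and no C(sp2)–C(sp3) coupling is needed.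

**Alternative 3:** cut C4–C4a, C4–C3 and O1–C2 with carbon monoxide as a third component. The forward key step is a palladium-catalysed carbonylative annulation of 2-iodo-3,5-dimethoxyphenol A5 with 3 and CO. The chosen plan is preferred on mechanistic grounds: an aryl–palladium species carbopalladates an internal alkyne before CO inserts, so CO enters after the alkyne. Lactonisation should then give a 3,4-disubstituted coumarin such as A6, an isomer of 5, and not the chromone. In the chosen plan the carbonyl carbon is already bound to ring A as the formyl group, so the order acyl-then-alkyne is fixed by the substrate. A5 would also require a regioselective iodination.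

Key step: step 2

## Route

Step 1
Reactants: 1 5-iodo-1,2,3-trimethoxybenzene; 2 5-methylhex-1-yne
Product: 3 1,2,3-trimethoxy-5-(5-methylhex-1-yn-1-yl)benzene
Conditions: PdCl2(PPh3)2 (2 mol%), CuI (4 mol%), Et3N/THF (degassed), 2 (1.3 equiv), rt to 50 °C, argon
Reagents that add atoms: none
Why: Sonogashira coupling of an aryl iodide with a terminal alkyl acetylene; the iodide undergoes oxidative addition readily despite the electron-rich ring, the methyl ethers are inert, and rigorous degassing suppresses oxidative dimerisation of 2.

Step 2
Reactants: 3 1,2,3-trimethoxy-5-(5-methylhex-1-yn-1-yl)benzene; 4 2-hydroxy-4,6-dimethoxybenzaldehyde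
Product: 5 5,7-dimethoxy-3-(3-methylbutyl)-2-(3,4,5-trimethoxyphenyl)-4H-chromen-4-one
Conditions: [RhCl(cod)]2 (2 mol%), 1,2,3,4-tetraphenylcyclopenta-1,3-diene (8 mol%), Cu(OAc)2·H2O (2.2 equiv), 3 (1.2 equiv), o-xylene, 140 °C, N2
Reagents that add atoms: none
Why: This is the rhodium-catalysed, copper-mediated oxidative annulation of a salicylaldehyde with an internal alkyne through formyl C–H and O–H cleavage, a known reaction type whose closest relatives are the Rh(III)-catalysed oxidative annulations of benzoic acids and benzamides with alkynes to isocoumarins and isoquinolones. Acetate-assisted exchange gives a rhodium aryloxide of 4; the chelate holds the metal next to the formyl C–H bond, which is cleaved to a five-membered acyl(aryloxy)rhodacycle; 3 inserts into the Rh–acyl bond to give a seven-membered oxarhodacycle; C–O reductive elimination releases 5 and Rh(I), which two equivalents of Cu(OAc)2 reoxidise. Ring C is closed as a formal [4+2] oxidative annulation (O1, C8a, C4a and C4 from 4; C3 and C2 from 3): the C4–C3 bond forms intermolecularly by migratory insertion and the ring-closing event is C(sp2)–O reductive elimination forming O1–C2. No stereocentre is created. The step needs the acyl carbon to bond to the alkyl-bearing alkyne carbon; the aryl/alkyl difference in 3 should secure this, because on insertion the metal ends on the aryl-substituted carbon (benzyl-like stabilisation of the Rh–C bond, larger group next to the metal), the same sense that places the aryl group next to the heteroatom in related annulations, so that aryl ends on C2 and isopentyl on C3. Selectivity for the formyl C–H bond over aryl C–H bonds is secured by the single free ortho hydroxyl of 4, all other oxygens being methyl ethers that cannot bind as anionic ligands. Decarbonylation is disfavoured because CO extrusion from the five-membered chelate would require a strained four-membered oxarhodacycle. The methyl ethers keep the future pyrogallol ring inert towards Cu(II) at 140 °C.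

Step 3
Reactants: 5 5,7-dimethoxy-3-(3-methylbutyl)-2-(3,4,5-trimethoxyphenyl)-4H-chromen-4-one
Product: 6 asplenetin, 5,7-dihydroxy-3-(3-methylbutyl)-2-(3,4,5-trihydroxyphenyl)-4H-chromen-4-one
Conditions: BBr3 (1 M in CH2Cl2, 12 equiv), CH2Cl2, −78 °C to rt (40 °C if needed), argon; then ice-water, degassed work-up with aqueous ascorbic acid
Reagents that add atoms: none
Why: Lewis acid-mediated cleavage of aryl methyl ethers (bromide attacks the methyl group of the boron-complexed ether); the chelated 5-OMe and the three contiguous B-ring ethers should cleave fastest, the excess reagent and extended time are aimed at the 7-OMe, and the chromone, its tetrasubstituted double bond and the saturated chain are inert to BBr3.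

## Compound list

1 | 5-iodo-1,2,3-trimethoxybenzene | COc1cc(I)cc(OC)c1OC | starting material
2 | 5-methylhex-1-yne | CC(C)CCC#C | starting material
3 | 1,2,3-trimethoxy-5-(5-methylhex-1-yn-1-yl)benzene | CC(C)CCC#Cc1cc(OC)c(OC)c(OC)c1 | intermediate
4 | 2-hydroxy-4,6-dimethoxybenzaldehyde | COc1cc(O)c(C=O)c(OC)c1 | starting material
5 | 5,7-dimethoxy-3-(3-methylbutyl)-2-(3,4,5-trimethoxyphenyl)-4H-chromen-4-one | CC(C)CCc1c(-c2cc(OC)c(OC)c(OC)c2)oc2cc(OC)cc(OC)c2c1=O | intermediate
6 | asplenetin, 5,7-dihydroxy-3-(3-methylbutyl)-2-(3,4,5-trihydroxyphenyl)-4H-chromen-4-one | CC(C)CCc1c(-c2cc(O)c(O)c(O)c2)oc2cc(O)cc(O)c2c1=O | target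

## Step count and least certain steps

Total step count: 3. Longest linear sequence: 3 steps (1 and 2 to 3, then 5, then 6).

**Step 2 (key step).** The methoxy group ortho to the formyl group crowds the acyl–rhodium centre and the formyl group is strongly hydrogen-bonded, so three processes may intervene:
- slow formyl C–H metalation;
- protonolysis of the alkenyl–rhodium bond before C–O bond formation (net hydroacylation without ring closure);
- decarbonylation at 140 °C.

Erosion of the insertion regioselectivity with an alkyne whose aryl group is hindered by two meta substituents is a further possibility.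

The fallback is a polar, metal-free construction of ring C that sets out from 4 and returns to the route at 5. Addition of 4-methylpentylmagnesium bromide (2.5 equiv, THF, 0 °C to rt; the first equivalent is consumed by the phenol) to 4 should give racemic 2-(1-hydroxy-5-methylhexyl)-3,5-dimethoxyphenol F1. Oxidation of the benzylic alcohol with MnO2 in CH2Cl2 should give 1-(2-hydroxy-4,6-dimethoxyphenyl)-5-methylhexan-1-one F2. Claisen–Schmidt condensation of this ketone with 3,4,5-trimethoxybenzaldehyde (KOH, EtOH, 50 °C) should give the α-alkylchalcone (2E)-1-(2-hydroxy-4,6-dimethoxyphenyl)-5-methyl-2-[(3,4,5-trimethoxyphenyl)methylidene]hexan-1-one F3. Iodine-catalysed oxidative cyclisation in DMSO at 130 °C (oxa-Michael addition, α-iodination, elimination) should convert it into 5. The regiochemistry is then fixed by the carbon skeleton and does not depend on an insertion event.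

**Step 3.** Cleavage of the non-chelated 7-O-methyl ether may remain incomplete under conditions that the rest of the molecule tolerates. The liberated pyrogallol ring may also be oxidised during aqueous work-up and purification.

The fallback changes the protecting groups to benzyl ethers, so that the final unmasking is a neutral hydrogenolysis. It sets out from 1 and 4, uses 2, and rejoins the route at 6.
- B-ring partner: demethylation of 1 with BBr3 should give 5-iodobenzene-1,2,3-triol F4. Benzylation (BnBr, K2CO3, DMF) should give 1,2,3-tris(benzyloxy)-5-iodobenzene F5. Sonogashira coupling with 2 under the conditions of step 1 should give 1,2,3-tris(benzyloxy)-5-(5-methylhex-1-yn-1-yl)benzene F6.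
- A-ring partner: demethylation of 4 with BBr3 should give 2,4,6-trihydroxybenzaldehyde F7. Benzylation with two equivalents of BnBr (K2CO3, DMF) should leave one hydrogen-bonded ortho hydroxyl free and give 2,4-bis(benzyloxy)-6-hydroxybenzaldehyde F8.
- Annulation and unmasking: annulation of the two benzyl-protected partners under the conditions of step 2 should give 5,7-bis(benzyloxy)-3-(3-methylbutyl)-2-[3,4,5-tris(benzyloxy)phenyl]-4H-chromen-4-one F9. Hydrogenolysis (H2, Pd/C, EtOAc/MeOH, rt) with filtration under argon should deliver 6 with toluene as the only by-product; the tetrasubstituted, conjugated C2=C3 bond should survive.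

**Step 1.** Oxidative homocoupling of 2 under copper/amine conditions may compete if traces of oxygen are present, and the volatility of 2 may deplete it at 50 °C.

The fallback removes copper and amine by using a preformed alkynylmetal. It sets out from 2 and 1 and returns at 3. Deprotonation of 2 with n-BuLi (THF, −78 °C) should give (5-methylhex-1-yn-1-yl)lithium F10. Transmetalation with ZnCl2 should give chloro(5-methylhex-1-yn-1-yl)zinc F11. Negishi coupling of this reagent with 1 (Pd(PPh3)4, THF, rt to 50 °C) should give 3.

## Further compounds

F1 | step 2 | (±)-2-(1-hydroxy-5-methylhexyl)-3,5-dimethoxyphenol | CC(C)CCCC(O)c1c(O)cc(OC)cc1OC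
F2 | step 2 | 1-(2-hydroxy-4,6-dimethoxyphenyl)-5-methylhexan-1-one | CC(C)CCCC(=O)c1c(O)cc(OC)cc1OC
F3 | step 2 | (2E)-1-(2-hydroxy-4,6-dimethoxyphenyl)-5-methyl-2-[(3,4,5-trimethoxyphenyl)methylidene]hexan-1-one | CC(C)CC/C(=C\c1cc(OC)c(OC)c(OC)c1)C(=O)c1c(O)cc(OC)cc1OC
F4 | step 3 | 5-iodobenzene-1,2,3-triol | Oc1cc(I)cc(O)c1O
F5 | step 3 | 1,2,3-tris(benzyloxy)-5-iodobenzene | Ic1cc(OCc2ccccc2)c(OCc2ccccc2)c(OCc2ccccc2)c1
F6 | step 3 | 1,2,3-tris(benzyloxy)-5-(5-methylhex-1-yn-1-yl)benzene | CC(C)CCC#Cc1cc(OCc2ccccc2)c(OCc2ccccc2)c(OCc2ccccc2)c1
F7 | step 3 | 2,4,6-trihydroxybenzaldehyde | O=Cc1c(O)cc(O)cc1O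
F8 | step 3 | 2,4-bis(benzyloxy)-6-hydroxybenzaldehyde | O=Cc1c(O)cc(OCc2ccccc2)cc1OCc1ccccc1
F9 | step 3 | 5,7-bis(benzyloxy)-3-(3-methylbutyl)-2-[3,4,5-tris(benzyloxy)phenyl]-4H-chromen-4-one | CC(C)CCc1c(-c2cc(OCc3ccccc3)c(OCc3ccccc3)c(OCc3ccccc3)c2)oc2cc(OCc3ccccc3)cc(OCc3ccccc3)c2c1=O
F10 | step 1 | (5-methylhex-1-yn-1-yl)lithium | CC(C)CCC#C[Li]
F11 | step 1 | chloro(5-methylhex-1-yn-1-yl)zinc | CC(C)CCC#C[Zn]Cl
A1 | alternative 1 | 3,5-dimethoxy-2-(5-methylhexanoyl)phenyl 3,4,5-trimethoxybenzoate | CC(C)CCCC(=O)c1c(OC(=O)c2cc(OC)c(OC)c(OC)c2)cc(OC)cc1OC
A2 | alternative 1 | (±)-1-(2-hydroxy-4,6-dimethoxyphenyl)-2-(3-methylbutyl)-3-(3,4,5-trimethoxyphenyl)propane-1,3-dione | CC(C)CCC(C(=O)c1cc(OC)c(OC)c(OC)c1)C(=O)c1c(O)cc(OC)cc1OC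
A3 | alternative 2 | 1-(2,4,6-trimethoxyphenyl)-3-(3,4,5-trimethoxyphenyl)prop-2-yn-1-one | COc1cc(OC)c(C(=O)C#Cc2cc(OC)c(OC)c(OC)c2)c(OC)c1
A4 | alternative 2 | 3-iodo-5,7-dimethoxy-2-(3,4,5-trimethoxyphenyl)-4H-chromen-4-one | COc1cc(OC)c2c(c1)oc(-c1cc(OC)c(OC)c(OC)c1)c(I)c2=O
A5 | alternative 3 | 2-iodo-3,5-dimethoxyphenol | COc1cc(O)c(I)c(OC)c1
A6 | alternative 3 | 5,7-dimethoxy-4-(3-methylbutyl)-3-(3,4,5-trimethoxyphenyl)-2H-chromen-2-one | O=c1oc2cc(OC)cc(OC)c2c(CCC(C)C)c1-c1cc(OC)c(OC)c(OC)c1
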